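**Retrosynthetic overview**
1. Target 12 (7S,8S,8′R; the two ring substituents are cis) ⇐ benzylidene-oxolane 10, by syn-hydrogenation of the exocyclic C-7′=C-8′ bond anti to the C-8 side chain, with loss of both benzyl groups and the silyl group; C-8′ is made last.
2. 10 ⇐ 9: the only ring, the oxolane, is closed by loss of water between O-9 and C-9′ of an allylic seco-lignan 1,4-diol, before C-8′ is a stereocentre, so that the ring relays C-8 to C-8′.
3. 9 ⇐ 8 ⇐ 7 + 1: LiAlH4 reduction of an anti-aldol adduct; C-7 and C-8 come from an auxiliary-controlled MgCl2-catalysed anti-aldol.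
4. 7 ⇐ 4 + 5; 4 ⇐ 1 + 2: a Stobbe condensation supplies C-7′ to C-9′, C-8 and C-9 with the E-alkene.
5. Ring order: both arenes are bought; the oxolane is formed in step 5.

Assumptions (one line): lignan numbering is used (C-7 carbinol, C-8/C-8′ ring CH, C-9/C-9′ ring CH2); the oxolane is presumed to arise in the plant by loss of water between O-9 and C-9′ of an 8,8′-linked 1,4-diol; the MgCl2 anti-aldol is taken to follow the chelated Z-enolate model (recalled, not checked against the original report), which makes the (S)-auxiliary the right one.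

Step 1
Reactants: 1 3-(benzyloxy)-4-methoxybenzaldehyde; 2 diethyl succinate
Product: 4 (3E)-4-[3-(benzyloxy)-4-methoxyphenyl]-3-(ethoxycarbonyl)but-3-enoic acid, via Stobbe lactone 3 (not isolated)
Conditions: KOtBu, tBuOH, reflux; then HCl (aq)
Reagents that add atoms: none
Why: Stobbe condensation: the succinate enolate adds to the aldehyde, the alkoxide lactonises onto the distal ester to give 3, and base-induced E1cB ring opening gives the (E)-arylidene half-ester (aryl cis to the CH2CO2H arm) with only the distal carboxyl freed.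

Step 2
Reactants: 4 (3E)-4-[3-(benzyloxy)-4-methoxyphenyl]-3-(ethoxycarbonyl)but-3-enoic acid; 5 (4S)-4-benzyl-1,3-oxazolidin-2-one
Product: 7 (4S)-4-benzyl-3-{(3E)-4-[3-(benzyloxy)-4-methoxyphenyl]-3-(ethoxycarbonyl)but-3-enoyl}-1,3-oxazolidin-2-one, via mixed pivalic anhydride 6 (not isolated)
Conditions: Et3N, tBuCOCl, THF, −20 °C; then LiCl, 5, −20 °C → rt
Reagents that add atoms: pivaloyl chloride, CC(C)(C)C(Cl)=O (its acyl group is carried only by intermediate 6 and leaves again as pivalic acid)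
Why: N-acylation of an oxazolidinone through a mixed pivalic anhydride (LiCl/Et3N variant): the oxazolidinone attacks the less hindered carbonyl of 6, which attaches the auxiliary without touching the conjugated ester or the alkene geometry.

Step 3
Reactants: 7 (4S)-4-benzyl-3-{(3E)-4-[3-(benzyloxy)-4-methoxyphenyl]-3-(ethoxycarbonyl)but-3-enoyl}-1,3-oxazolidin-2-one; 1 3-(benzyloxy)-4-methoxybenzaldehyde
Product: 8 (4S)-4-benzyl-3-[(2R,3E)-2-{(S)-[3-(benzyloxy)-4-methoxyphenyl][(trimethylsilyl)oxy]methyl}-4-[3-(benzyloxy)-4-methoxyphenyl]-3-(ethoxycarbonyl)but-3-enoyl]-1,3-oxazolidin-2-one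
Conditions: MgCl2 (20 mol%), Et3N, Me3SiCl, EtOAc, 23 °C
Reagents that add atoms: chlorotrimethylsilane, C[Si](C)(C)Cl
Why: Evans MgCl2-catalysed direct anti-aldol reaction: soft enolisation gives the chelated Z-enolate, which adds through its α-carbon to the non-enolisable aldehyde on the face away from the auxiliary benzyl group (boat transition state) to give the 7,8-anti adduct (C-7 S, C-8 R by CIP), and in situ silylation of the aldolate turns the catalyst over and masks O-7.

Step 4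
Reactants: 8 (4S)-4-benzyl-3-[(2R,3E)-2-{(S)-[3-(benzyloxy)-4-methoxyphenyl][(trimethylsilyl)oxy]methyl}-4-[3-(benzyloxy)-4-methoxyphenyl]-3-(ethoxycarbonyl)but-3-enoyl]-1,3-oxazolidin-2-one
Product: 9 (2S,3E)-2-{(S)-[3-(benzyloxy)-4-methoxyphenyl][(trimethylsilyl)oxy]methyl}-3-{[3-(benzyloxy)-4-methoxyphenyl]methylidene}butane-1,4-diol
Conditions: LiAlH4, THF, −30 → 0 °C; Na2SO4·10H2O
Reagents that add atoms: none
Why: Hydride reduction: LiAlH4 cleaves the N-acyl oxazolidinone at the exocyclic carbonyl to the C-9 primary alcohol and reduces the conjugated ester 1,2 to the C-9′ allylic alcohol at low temperature, so no stereocentre is touched (C-8 becomes S only because the CIP priorities change).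

Step 5
Reactants: 9 (2S,3E)-2-{(S)-[3-(benzyloxy)-4-methoxyphenyl][(trimethylsilyl)oxy]methyl}-3-{[3-(benzyloxy)-4-methoxyphenyl]methylidene}butane-1,4-diol
Product: 10 {(S)-[3-(benzyloxy)-4-methoxyphenyl][(3S,4E)-4-{[3-(benzyloxy)-4-methoxyphenyl]methylidene}oxolan-3-yl]methoxy}trimethylsilane
Conditions: PPh3, DIAD, THF, 0 °C → rt
Reagents that add atoms: none
Why: Mitsunobu cyclodehydration of a 1,4-diol: one primary hydroxyl becomes an oxyphosphonium leaving group and the other displaces it in a 5-exo-tet closure (O-7 is silylated and cannot compete), so the oxolane is made by the same net loss of water between O-9 and C-9′ that is presumed in the plant, with no stereocentre involved.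

Step 6
Reactants: 10 {(S)-[3-(benzyloxy)-4-methoxyphenyl][(3S,4E)-4-{[3-(benzyloxy)-4-methoxyphenyl]methylidene}oxolan-3-yl]methoxy}trimethylsilane
Product: 12 (S)-[(3S,4R)-4-(3-hydroxy-4-methoxybenzyl)oxolan-3-yl](3-hydroxy-4-methoxyphenyl)methanol, via O-7 silyl ether 11 (not isolated)
Conditions: H2 (1 atm), Pd/C (10 wt% Pd), EtOAc, rt; filter; K2CO3 (cat.), MeOH, rt
Reagents that add atoms: none
Why: Heterogeneous catalytic hydrogenation with hydrogenolysis of both benzyl ethers: A(1,3) strain with the (E)-aryl group holds the C-8 side chain pseudo-axial, so H2 is added syn to the exocyclic alkene from the opposite face and the new benzyl group ends up cis to that side chain (C-8′ R), after which K2CO3/MeOH methanolysis removes the silyl ether.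

**Compound list**
1 | 3-(benzyloxy)-4-methoxybenzaldehyde (O-benzylisovanillin) | `COc1ccc(C=O)cc1OCc1ccccc1` | starting material
2 | diethyl succinate | `CCOC(=O)CCC(=O)OCC` | starting material
3 | ethyl 2-[3-(benzyloxy)-4-methoxyphenyl]-5-oxooxolane-3-carboxylate (Stobbe lactone; stereoisomer mixture, both centres are lost on ring opening) | `CCOC(=O)C1CC(=O)OC1c1ccc(OC)c(OCc2ccccc2)c1` | intermediate (not isolated)
4 | (3E)-4-[3-(benzyloxy)-4-methoxyphenyl]-3-(ethoxycarbonyl)but-3-enoic acid | `CCOC(=O)/C(CC(=O)O)=C/c1ccc(OC)c(OCc2ccccc2)c1` | intermediate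
5 | (4S)-4-benzyl-1,3-oxazolidin-2-one | `O=C1OC[C@H](Cc2ccccc2)N1` | starting material
6 | (3E)-4-[3-(benzyloxy)-4-methoxyphenyl]-3-(ethoxycarbonyl)but-3-enoic 2,2-dimethylpropanoic anhydride | `CCOC(=O)/C(CC(=O)OC(=O)C(C)(C)C)=C/c1ccc(OC)c(OCc2ccccc2)c1` | intermediate (not isolated)
7 | (4S)-4-benzyl-3-{(3E)-4-[3-(benzyloxy)-4-methoxyphenyl]-3-(ethoxycarbonyl)but-3-enoyl}-1,3-oxazolidin-2-one | `CCOC(=O)/C(CC(=O)N1C(=O)OC[C@@H]1Cc1ccccc1)=C/c1ccc(OC)c(OCc2ccccc2)c1` | intermediate
8 | (4S)-4-benzyl-3-[(2R,3E)-2-{(S)-[3-(benzyloxy)-4-methoxyphenyl][(trimethylsilyl)oxy]methyl}-4-[3-(benzyloxy)-4-methoxyphenyl]-3-(ethoxycarbonyl)but-3-enoyl]-1,3-oxazolidin-2-one | `C[Si](C)(C)O[C@H](c1ccc(OC)c(OCc2ccccc2)c1)[C@H](C(=O)N1C(=O)OC[C@@H]1Cc1ccccc1)/C(C(=O)OCC)=C\c1ccc(OC)c(OCc2ccccc2)c1` | intermediate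
9 | (2S,3E)-2-{(S)-[3-(benzyloxy)-4-methoxyphenyl][(trimethylsilyl)oxy]methyl}-3-{[3-(benzyloxy)-4-methoxyphenyl]methylidene}butane-1,4-diol | `C[Si](C)(C)O[C@H](c1ccc(OC)c(OCc2ccccc2)c1)[C@H](CO)/C(CO)=C\c1ccc(OC)c(OCc2ccccc2)c1` | intermediate
10 | {(S)-[3-(benzyloxy)-4-methoxyphenyl][(3S,4E)-4-{[3-(benzyloxy)-4-methoxyphenyl]methylidene}oxolan-3-yl]methoxy}trimethylsilane | `C[Si](C)(C)O[C@H](c1ccc(OC)c(OCc2ccccc2)c1)[C@@H]1COC/C1=C/c1ccc(OC)c(OCc2ccccc2)c1` | intermediate
11 | {(S)-(3-hydroxy-4-methoxyphenyl)[(3S,4R)-4-(3-hydroxy-4-methoxybenzyl)oxolan-3-yl]methoxy}trimethylsilane | `C[Si](C)(C)O[C@H](c1ccc(OC)c(O)c1)[C@@H]1COC[C@@H]1Cc1ccc(OC)c(O)c1` | intermediate (not isolated)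
12 | (S)-[(3S,4R)-4-(3-hydroxy-4-methoxybenzyl)oxolan-3-yl](3-hydroxy-4-methoxyphenyl)methanol (7S,8S,8′R) | `COc1ccc(C[C@H]2COC[C@H]2[C@H](O)c2ccc(OC)c(O)c2)cc1O` | target

**Totals**
Total steps: 6. Longest linear sequence: 6 steps (1 → 4 → 7 → 8 → 9 → 10 → 12).

**Three steps most likely to fail**

Step 3 (anti-aldol). The vinylogous enolate of 7 may react slowly with the electron-rich aldehyde, react at its γ-carbon, or shift the double bond into conjugation, and the sense of induction rests on the chelate model. The fallback sets out from 7 and comes back at 8; it makes the two centres one after the other instead of together. Commercial 3-(benzyloxy)-4-methoxybenzoic acid is converted with (COCl)2 and catalytic DMF into 3-(benzyloxy)-4-methoxybenzoyl chloride F1. The sodium enolate of 7 (NaN(SiMe3)2, THF, −78 °C) is C-acylated by F1 on the face away from the auxiliary benzyl group to give the β-keto imide F2, in which C-8 is fixed by the auxiliary and held against enolisation by A(1,3) strain. Reagent-controlled ketone reduction (the enantiomer of 2-methyl-CBS-oxazaborolidine chosen for the required C-7 configuration, BH3·SMe2, aryl as the large group) gives the 7S anti-hydroxy imide F3, and Me3SiCl/imidazole returns 8.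

Step 4 (reduction). The trimethylsilyl ether may be cleaved or migrate from O-7 to the O-9 aluminium alkoxide, and some 1,4-reduction of the enoate is possible. The fallback sets out from 8 and comes back at 12; it gives up the silyl group and closes the ring on the free triol by activating O-9 only. LiAlH4 followed by K2CO3/MeOH gives the triol F4. Bu2SnO (cat.), TsCl and Et3N sulfonylate the primary oxygen of the 7,9-(1,3)-diol through its six-membered stannylene acetal, giving the O-9 monotosylate F5. With NaH in THF only O-9′ can close a five-membered ring onto C-9 (O-7 could only form an oxetane), giving the hydroxy-oxolane F6, and H2 over Pd/C then delivers 12 directly.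

Step 6 (hydrogenation). Pd may cleave the allylic C-9′–O bond or move the double bond into the ring before it is saturated, and the cis:trans ratio is unproven for this ether. The fallback sets out from 9 and comes back at 11; it sets C-8′ on a lactone, where cis-selective hydrogenation of α-benzylidene-γ-butyrolactones is the classical entry to cis-dibenzylbutyrolactone lignans. MnO2 in CH2Cl2 oxidises the allylic alcohol of 9 and the resulting lactol to the α-benzylidene lactone F7. H2 over Rh/Al2O3 in EtOAc adds anti to the C-8 substituent and leaves the benzyl ethers, giving the cis-lactone F8. LiAlH4 gives the saturated diol F9, PPh3/DIAD closes the protected cis-oxolane F10, and H2 over Pd/C removes both benzyl groups to give 11, which is desilylated as in step 6.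

**Further compounds**
F1 | step 3 | 3-(benzyloxy)-4-methoxybenzoyl chloride | `COc1ccc(C(Cl)=O)cc1OCc1ccccc1`
F2 | step 3 | (4S)-4-benzyl-3-{(2R,3E)-2-[3-(benzyloxy)-4-methoxybenzoyl]-4-[3-(benzyloxy)-4-methoxyphenyl]-3-(ethoxycarbonyl)but-3-enoyl}-1,3-oxazolidin-2-one | `O=C(c1ccc(OC)c(OCc2ccccc2)c1)[C@H](C(=O)N1C(=O)OC[C@@H]1Cc1ccccc1)/C(C(=O)OCC)=C\c1ccc(OC)c(OCc2ccccc2)c1`
F3 | step 3 | (4S)-4-benzyl-3-[(2R,3E)-2-{(S)-[3-(benzyloxy)-4-methoxyphenyl](hydroxy)methyl}-4-[3-(benzyloxy)-4-methoxyphenyl]-3-(ethoxycarbonyl)but-3-enoyl]-1,3-oxazolidin-2-one | `O[C@H](c1ccc(OC)c(OCc2ccccc2)c1)[C@H](C(=O)N1C(=O)OC[C@@H]1Cc1ccccc1)/C(C(=O)OCC)=C\c1ccc(OC)c(OCc2ccccc2)c1`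
F4 | step 4 | (2S,3E)-2-{(S)-[3-(benzyloxy)-4-methoxyphenyl](hydroxy)methyl}-3-{[3-(benzyloxy)-4-methoxyphenyl]methylidene}butane-1,4-diol | `O[C@H](c1ccc(OC)c(OCc2ccccc2)c1)[C@H](CO)/C(CO)=C\c1ccc(OC)c(OCc2ccccc2)c1`
F5 | step 4 | (2S,3E)-2-{(S)-[3-(benzyloxy)-4-methoxyphenyl](hydroxy)methyl}-3-{[3-(benzyloxy)-4-methoxyphenyl]methylidene}-4-hydroxybutyl 4-methylbenzenesulfonate | `O[C@H](c1ccc(OC)c(OCc2ccccc2)c1)[C@H](COS(=O)(=O)c1ccc(C)cc1)/C(CO)=C\c1ccc(OC)c(OCc2ccccc2)c1`
F6 | step 4 | (S)-[3-(benzyloxy)-4-methoxyphenyl][(3S,4E)-4-{[3-(benzyloxy)-4-methoxyphenyl]methylidene}oxolan-3-yl]methanol | `O[C@H](c1ccc(OC)c(OCc2ccccc2)c1)[C@@H]1COC/C1=C/c1ccc(OC)c(OCc2ccccc2)c1`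
F7 | step 6 | (3E,4S)-3-{[3-(benzyloxy)-4-methoxyphenyl]methylidene}-4-{(S)-[3-(benzyloxy)-4-methoxyphenyl][(trimethylsilyl)oxy]methyl}oxolan-2-one | `C[Si](C)(C)O[C@H](c1ccc(OC)c(OCc2ccccc2)c1)[C@@H]1COC(=O)/C1=C/c1ccc(OC)c(OCc2ccccc2)c1`
F8 | step 6 | (3R,4S)-3-[3-(benzyloxy)-4-methoxybenzyl]-4-{(S)-[3-(benzyloxy)-4-methoxyphenyl][(trimethylsilyl)oxy]methyl}oxolan-2-one | `C[Si](C)(C)O[C@H](c1ccc(OC)c(OCc2ccccc2)c1)[C@@H]1COC(=O)[C@@H]1Cc1ccc(OC)c(OCc2ccccc2)c1`
F9 | step 6 | (2S,3R)-2-{(S)-[3-(benzyloxy)-4-methoxyphenyl][(trimethylsilyl)oxy]methyl}-3-[3-(benzyloxy)-4-methoxybenzyl]butane-1,4-diol | `C[Si](C)(C)O[C@H](c1ccc(OC)c(OCc2ccccc2)c1)[C@H](CO)[C@H](CO)Cc1ccc(OC)c(OCc2ccccc2)c1`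
F10 | step 6 | {(S)-[3-(benzyloxy)-4-methoxyphenyl][(3S,4R)-4-[3-(benzyloxy)-4-methoxybenzyl]oxolan-3-yl]methoxy}trimethylsilane | `C[Si](C)(C)O[C@H](c1ccc(OC)c(OCc2ccccc2)c1)[C@@H]1COC[C@@H]1Cc1ccc(OC)c(OCc2ccccc2)c1`
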